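## Retrosynthetic overview

1. The (E)-propenyl group is disconnected last (Suzuki–Miyaura) to a 5-bromo-dihydrobenzofuran, so no styrenic alkene is present during ring construction.
2. Key disconnection, a formal [4+1]: C2–C3 and C2–O1 are cut to an ortho-quinone methide (O1, C7a, C3a, C3; C3 electrophilic) and a one-carbon unit for C2.
3. C2 is by nature the electrophilic carbonyl carbon of 3,4,5-trimethoxybenzaldehyde (C2–O and C7a–O are 1,4-related, a dissonant pattern). Its polarity is reversed by using it as a chiral benzylic sulfonium ylide (an α-oxybenzyl anion equivalent), which adds to the methide carbon (C2–C3) and then loses the sulfide in the ring closure, setting both stereocentres.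
4. The ylide comes from isothiocineole (one step from (S)-limonene and sulfur) and 3,4,5-trimethoxybenzyl bromide. The quinone methide is released at low temperature in the key step itself, from the tert-butyl carbonate of 5-bromo-2-hydroxy-3-methoxybenzaldehyde by MeMgBr addition, which also brings in the C3 methyl group.
5. Ring order: both benzene rings are bought; the dihydrofuran ring is the only ring made, in the key step.

Assumption: the SMILES is read as the (2R,3R)-trans isomer with an (E)-propenyl group; the sense of induction in step 4 is derived from a steric model of the ylide, not from a measured result.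

## Route

Step 1
Reactants: 1 (S)-(−)-limonene
Product: 2 (1S,4S,5S)-isothiocineole
Conditions: S8, γ-terpinene (1 equiv), neat, 110 °C, 24 h; vacuum distillation
Reagents that add atoms: sulfur (S8), `S1SSSSSSS1`
Why: Radical addition of sulfur across the two alkenes of 1 (thiyl radical cyclisation) with γ-terpinene as hydrogen-atom donor closes the 6-thiabicyclo[3.2.1]octane; the limonene stereocentre is untouched and the rigid bicycle fixes the two new centres relative to it.

Step 2
Reactants: 2 (1S,4S,5S)-isothiocineole; 3 3,4,5-trimethoxybenzyl bromide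
Product: 4 (1S,4S,5S,6S)-4,7,7-trimethyl-6-(3,4,5-trimethoxybenzyl)-6-thiabicyclo[3.2.1]octan-6-ium tetrafluoroborate
Conditions: NaBF4 (5 equiv), CH2Cl2/H2O, rt, 48 h
Reagents that add atoms: sodium tetrafluoroborate, `[Na+].F[B-](F)(F)F`
Why: SN2 S-benzylation (sulfonium salt formation) occurs at the exo lone pair, on the side of the one-carbon bridge and away from the three-carbon bridge, so a single sulfonium diastereomer forms, and exchange of bromide for BF4− stops dealkylation.

Step 3
Reactants: 5 5-bromo-2-hydroxy-3-methoxybenzaldehyde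
Product: 6 tert-butyl (4-bromo-2-formyl-6-methoxyphenyl) carbonate
Conditions: Boc2O (1.1 equiv), 4-(dimethylamino)pyridine (5 mol %), CH2Cl2, 0 °C to rt
Reagents that add atoms: di-tert-butyl dicarbonate, `CC(C)(C)OC(=O)OC(=O)OC(C)(C)C`
Why: Nucleophile-catalysed O-acylation of the phenol (Boc protection) leaves the aldehyde untouched and forms no stereocentre; the aryl carbonate is the latent leaving group for the quinone methide in step 4.

Step 4
Reactants: 4 (1S,4S,5S,6S)-4,7,7-trimethyl-6-(3,4,5-trimethoxybenzyl)-6-thiabicyclo[3.2.1]octan-6-ium tetrafluoroborate; 6 tert-butyl (4-bromo-2-formyl-6-methoxyphenyl) carbonate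
Product: 12 (2R,3R)-5-bromo-7-methoxy-3-methyl-2-(3,4,5-trimethoxyphenyl)-2,3-dihydro-1-benzofuran, via magnesium alkoxide 7 (not isolated), via magnesium phenolate 8 (not isolated), via sulfonium ylide 9 (not isolated), via ortho-quinone methide 10 (not isolated), via betaine 11 (not isolated)
Conditions: 6, MeMgBr (1.05 equiv), THF, −78 °C, 30 min; then ylide from 4 (1.3 equiv) and LiN(SiMe3)2 (1.25 equiv), THF, −78 °C, added by cannula; −78 to −20 °C over 3 h; aq NH4Cl
Reagents that add atoms: methylmagnesium bromide, `C[Mg]Br`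
Why: Proposed new method: MeMgBr adds to the aldehyde of 6 and the alkoxide 7 takes over the Boc group (intramolecular O-to-O transfer through a six-membered transition state) to give phenolate 8, which on warming expels tert-butyl carbonate and releases the ortho-quinone methide 10 at low temperature, where tautomerisation to the vinylphenol is slow and the racemic carbinol centre is erased; the benzylic ylide 9, in which the carbon that is the electrophilic carbonyl carbon of 3,4,5-trimethoxybenzaldehyde in normal polarity acts as the nucleophile, adds to the equally electrophilic methide carbon (conjugate addition giving betaine 11), and the phenoxide of 11 then displaces isothiocineole by 5-exo-tet SN2 with inversion; the exo-S-benzyl ylide should react through the conformer with the aryl group beside the sulfur lone pair and on the face remote from the CMe2 group, which after inversion gives 2R, while the anti arrangement of the aryl group and the quinone methide ring in the C–C bond-forming transition state (E-configured 10) gives the 2,3-trans relationship and hence 3R; the closest known reactions are the low-temperature release of ortho-quinone methides from ortho-(tert-butoxycarbonyloxy)benzaldehydes and organomagnesium reagents with capture by a second carbon nucleophile, the formal [4+1] annulation of sulfonium ylides with ortho-quinone methides (trans-2,3-dihydrobenzofurans), and the asymmetric Corey–Chaykovsky epoxidation and aziridination with isothiocineole-derived benzylsulfonium salts.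

Step 5
Reactants: 12 (2R,3R)-5-bromo-7-methoxy-3-methyl-2-(3,4,5-trimethoxyphenyl)-2,3-dihydro-1-benzofuran; 13 (E)-prop-1-enylboronic acid pinacol ester
Product: 14 (2R,3R)-7-methoxy-3-methyl-5-[(1E)-prop-1-en-1-yl]-2-(3,4,5-trimethoxyphenyl)-2,3-dihydro-1-benzofuran
Conditions: Pd(OAc)2 (5 mol %), 2-dicyclohexylphosphino-2',6'-dimethoxybiphenyl (10 mol %), K3PO4, toluene/H2O, 80 °C
Reagents that add atoms: none
Why: Suzuki–Miyaura coupling of the electron-rich aryl bromide with retention of the E geometry of the alkenylboronate; the mildly basic conditions touch neither C2 nor C3.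

## Compound list

1 | (S)-(−)-limonene | `CC1=CC[C@H](CC1)C(C)=C` | starting material
2 | (1S,4S,5S)-isothiocineole, (1S,4S,5S)-4,7,7-trimethyl-6-thiabicyclo[3.2.1]octane | `C[C@H]1CC[C@H]2C[C@@H]1SC2(C)C` | intermediate
3 | 3,4,5-trimethoxybenzyl bromide | `COc1cc(CBr)cc(OC)c1OC` | starting material
4 | (1S,4S,5S,6S)-4,7,7-trimethyl-6-(3,4,5-trimethoxybenzyl)-6-thiabicyclo[3.2.1]octan-6-ium tetrafluoroborate (benzyl exo, on the side of C8) | `COc1cc(C[S@+]2[C@H]3C[C@H](CC[C@@H]3C)C2(C)C)cc(OC)c1OC.F[B-](F)(F)F` | intermediate
5 | 5-bromo-2-hydroxy-3-methoxybenzaldehyde | `O=Cc1cc(Br)cc(OC)c1O` | starting material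
6 | tert-butyl (4-bromo-2-formyl-6-methoxyphenyl) carbonate | `O=Cc1cc(Br)cc(OC)c1OC(=O)OC(C)(C)C` | intermediate
7 | rac-bromomagnesium 1-[5-bromo-2-(tert-butoxycarbonyloxy)-3-methoxyphenyl]ethan-1-olate | `CC(O[Mg]Br)c1cc(Br)cc(OC)c1OC(=O)OC(C)(C)C` | intermediate (not isolated)
8 | rac-bromomagnesium 4-bromo-2-[1-(tert-butoxycarbonyloxy)ethyl]-6-methoxyphenolate | `CC(OC(=O)OC(C)(C)C)c1cc(Br)cc(OC)c1O[Mg]Br` | intermediate (not isolated)
9 | sulfonium ylide of 4: (3,4,5-trimethoxyphenyl)methanide on the exo face of the (1S,4S,5S)-isothiocineolium sulfur | `COc1cc([CH-][S@+]2[C@H]3C[C@H](CC[C@@H]3C)C2(C)C)cc(OC)c1OC` | intermediate (not isolated)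
10 | (6E)-4-bromo-6-ethylidene-2-methoxycyclohexa-2,4-dien-1-one (ortho-quinone methide) | `C/C=C1\C=C(Br)C=C(OC)C1=O` | intermediate (not isolated)
11 | betaine: 4-bromo-2-methoxy-6-[(1S,2R)-1-(isothiocineolium-6-yl)-1-(3,4,5-trimethoxyphenyl)propan-2-yl]phenolate | `[O-]c1c(OC)cc(Br)cc1[C@@H](C)[C@@H](c1cc(OC)c(OC)c(OC)c1)[S@+]1[C@H]2C[C@H](CC[C@@H]2C)C1(C)C` | intermediate (not isolated)
12 | (2R,3R)-5-bromo-7-methoxy-3-methyl-2-(3,4,5-trimethoxyphenyl)-2,3-dihydro-1-benzofuran | `Brc1cc(OC)c2c(c1)[C@@H](C)[C@H](c1cc(OC)c(OC)c(OC)c1)O2` | intermediate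
13 | (E)-prop-1-enylboronic acid pinacol ester | `C/C=C/B1OC(C)(C)C(C)(C)O1` | starting material
14 | (2R,3R)-7-methoxy-3-methyl-5-[(1E)-prop-1-en-1-yl]-2-(3,4,5-trimethoxyphenyl)-2,3-dihydro-1-benzofuran | `C/C=C/c1cc(OC)c2c(c1)[C@@H](C)[C@H](c1cc(OC)c(OC)c(OC)c1)O2` | target

## Step count and risks

Total step count: 5. Longest linear sequence: 4 steps (1 → 2 → 4 → 12 → 14); the arene branch 5 → 6 → 12 → 14 has 3 steps.

Steps most likely to fail:

**Step 4.** Ylide 9 may rearrange or attack the carbonate group of 8 before quinone methide 10 is released. Quinone methide 10 carries a β-hydrogen and can tautomerise to the vinylphenol or oligomerise before the ylide captures it. The trans/cis ratio and the level and sense of induction are untested for this ylide–acceptor pair. A minor cis isomer would be (2R,3S) and separable by chromatography or crystallisation. The fallback sets out from aldehyde 5 and comes back at bromide 12. MeMgBr (2.5 equiv) in THF at 0 °C gives the diol rac-4-bromo-2-(1-hydroxyethyl)-6-methoxyphenol F1. 4-Methylbenzenesulfinic acid in CH2Cl2 at rt converts F1 by acid-promoted benzylic substitution into the crystalline sulfone rac-4-bromo-2-methoxy-6-[1-(4-methylbenzenesulfonyl)ethyl]phenol F2. With Cs2CO3 and a thiazolium carbene catalyst (3-benzyl-5-(2-hydroxyethyl)-4-methylthiazolium chloride, 20 mol %) in CH2Cl2, F2 loses sulfinate, and 3,4,5-trimethoxybenzaldehyde adds as its acyl anion equivalent to the quinone methide 10 so released. This gives the racemic ketone 2-(5-bromo-2-hydroxy-3-methoxyphenyl)-1-(3,4,5-trimethoxyphenyl)propan-1-one F3. Asymmetric transfer hydrogenation with dynamic kinetic resolution (RuCl(p-cymene)[(R,R)-TsDPEN], HCO2H/Et3N, 40 °C) reduces F3, whose α-centre racemises under the conditions, to (1R,2R)-2-(5-bromo-2-hydroxy-3-methoxyphenyl)-1-(3,4,5-trimethoxyphenyl)propan-1-ol F4. The catalyst fixes 1R and Felkin–Anh control is expected to select the 2R ketone. BF3·OEt2 in CH2Cl2 at −20 °C then ionises the benzylic alcohol, and the phenol closes the ring trans to the methyl group, giving 12 with 3R kept.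

**Step 2.** The electron-rich benzylic bromide 3 hydrolyses in the two-phase medium, and S-alkylation of the hindered sulfide is slow and reversible, so conversion may stall. The fallback sets out from sulfide 2 and comes back at ylide 9. 3,4,5-Trimethoxybenzyl alcohol and CF3SO3H (1.0 equiv) in Et2O at 0 °C alkylate 2 by a dehydrative SN1 path, with 2 in excess (1.5 equiv) to outrun Friedel–Crafts self-condensation of the benzylic cation. The salt (1S,4S,5S,6S)-4,7,7-trimethyl-6-(3,4,5-trimethoxybenzyl)-6-thiabicyclo[3.2.1]octan-6-ium trifluoromethanesulfonate F5 precipitates. LiN(SiMe3)2 in THF at −78 °C turns F5 into ylide 9, and step 4 then runs as written.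

**Step 5.** The aryl bromide is electron-rich, and the alkenylboronate can protodeboronate or lose geometric purity. The fallback sets out from bromide 12 and comes back at target 14. n-BuLi (1.05 equiv) in THF at −78 °C gives the aryllithium [(2R,3R)-7-methoxy-3-methyl-2-(3,4,5-trimethoxyphenyl)-2,3-dihydro-1-benzofuran-5-yl]lithium F6. This adds to propanal to give 1-[(2R,3R)-7-methoxy-3-methyl-2-(3,4,5-trimethoxyphenyl)-2,3-dihydro-1-benzofuran-5-yl]propan-1-ol F7 as both carbinol epimers. Mild dehydration (TsOH 2 mol %, toluene, 60 °C, or MsCl/Et3N then DBU) gives the conjugated E-alkene 14.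

## Further compounds

F1 | step 4 | rac-4-bromo-2-(1-hydroxyethyl)-6-methoxyphenol | `CC(O)c1cc(Br)cc(OC)c1O`
F2 | step 4 | rac-4-bromo-2-methoxy-6-[1-(4-methylbenzenesulfonyl)ethyl]phenol | `CC(c1cc(Br)cc(OC)c1O)S(=O)(=O)c1ccc(C)cc1`
F3 | step 4 | rac-2-(5-bromo-2-hydroxy-3-methoxyphenyl)-1-(3,4,5-trimethoxyphenyl)propan-1-one | `CC(C(=O)c1cc(OC)c(OC)c(OC)c1)c1cc(Br)cc(OC)c1O`
F4 | step 4 | (1R,2R)-2-(5-bromo-2-hydroxy-3-methoxyphenyl)-1-(3,4,5-trimethoxyphenyl)propan-1-ol | `C[C@H](c1cc(Br)cc(OC)c1O)[C@@H](O)c1cc(OC)c(OC)c(OC)c1`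
F5 | step 2 | (1S,4S,5S,6S)-4,7,7-trimethyl-6-(3,4,5-trimethoxybenzyl)-6-thiabicyclo[3.2.1]octan-6-ium trifluoromethanesulfonate | `COc1cc(C[S@+]2[C@H]3C[C@H](CC[C@@H]3C)C2(C)C)cc(OC)c1OC.[O-]S(=O)(=O)C(F)(F)F`
F6 | step 5 | [(2R,3R)-7-methoxy-3-methyl-2-(3,4,5-trimethoxyphenyl)-2,3-dihydro-1-benzofuran-5-yl]lithium | `[Li]c1cc(OC)c2c(c1)[C@@H](C)[C@H](c1cc(OC)c(OC)c(OC)c1)O2`
F7 | step 5 | 1-[(2R,3R)-7-methoxy-3-methyl-2-(3,4,5-trimethoxyphenyl)-2,3-dihydro-1-benzofuran-5-yl]propan-1-ol | `CCC(O)c1cc(OC)c2c(c1)[C@@H](C)[C@H](c1cc(OC)c(OC)c(OC)c1)O2`
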